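**Retrosynthetic overview**
- Target ⇐ Mitsunobu angeloylation with inversion at C8 ⇐ 8,10-anti diol ⇐ hydroxyl-directed reduction of a β-hydroxy enone, whose C10 centre comes from methyl (R)-glycidate.
- β-Hydroxy enone ⇐ C8–C9 bond made photochemically: decatungstate/nickel coupling of an aldehyde C–H bond with the terminal epoxide, on a sulfinate-masked enal, then sulfinate loss to restore C7=C14.
- Masked enal ⇐ isopropenyl group (ene-chlorination, N-oxide oxidation, sulfa-Michael); chlorohydrin ⇐ 3β,4β-epoxide ⇐ hydroxyl-directed epoxidation.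
- Ring oxygenation ⇐ (S)-carvone: Rubottom oxidation at C6, Mitsunobu inversion to the cis angelate, Luche reduction at C5.
- Rings: the cyclohexane ring is bought with (S)-carvone and no carbocycle is formed; one oxirane is made (step 4) and opened (step 7).

Convention (assumed for all names): target locants are used – ring C1 (carries the side chain), C2 (CH2), C3 (Cl), C4 (CH3, OH), C5 (OAc), C6 (ring angelate), side chain C7(=C14H2)–C8–C9–C10–C11(CH3)2; β = ring face of the C1 side chain, α = the other face; Ang = (2Z)-2-methylbut-2-enoyl; in carvone C5 is the carbonyl carbon and C6 its CH2 neighbour.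

**Route**

Step 1
Reactants: 1 (S)-(+)-carvone
Product: 4 6α-hydroxycarvone, via silyl dienol ether 2 (not isolated), via silyloxy ketone 3 (not isolated)
Conditions: LiN(iPr)2, Me3SiCl, THF, −78 °C; mCPBA, CH2Cl2, −20 → 0 °C; citric acid (cat.), MeOH, 0 °C
Reagents that add atoms: mCPBA (3-chloroperbenzoic acid), OOC(=O)c1cccc(Cl)c1
Why: Rubottom oxidation – the kinetic cross-conjugated silyl dienol ether is epoxidised at its enol-ether double bond on the α face, anti to the C1 isopropenyl group, so the carvone stereocentre sets C6–OH trans to it.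

Step 2
Reactants: 4 6α-hydroxycarvone; 5 angelic acid
Product: 6 6β-angeloyloxycarvone
Conditions: PPh3, DIAD, toluene, −20 → 0 °C
Reagents that add atoms: none
Why: Mitsunobu esterification – SN2 displacement of the oxyphosphonium at the ketone-activated C6 inverts it to the 6β (cis) ester, and the neutral, cold conditions keep the Z (angelate) geometry.

Step 3
Reactants: 6 6β-angeloyloxycarvone
Product: 7 5β-hydroxy-6β-angeloyloxy allylic alcohol
Conditions: NaBH4, CeCl3·7H2O, MeOH, −78 °C; AcOH quench
Reagents that add atoms: none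
Why: Luche 1,2-reduction – hydride attacks the enone carbonyl anti to the axial 6β-acyloxy group (Felkin–Anh, as in carvone → cis-carveol), giving the 5β-alcohol cis to the ester and the isopropenyl group.

Step 4
Reactants: 7 5β-hydroxy-6β-angeloyloxy allylic alcohol
Product: 8 3β,4β-epoxy alcohol
Conditions: VO(acac)2 (5 mol%), t-BuOOH, CH2Cl2, 0 → 23 °C
Reagents that add atoms: tert-butyl hydroperoxide, CC(C)(C)OO
Why: Hydroxyl-directed vanadium epoxidation (Sharpless–Michaelson) delivers oxygen syn to the 5β-OH, and the isopropenyl and angelate alkenes, which are not part of an allylic alcohol, do not react.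

Step 5
Reactants: 8 3β,4β-epoxy alcohol
Product: 9 3β,4β-epoxy 5β-acetate
Conditions: Ac2O, pyridine, DMAP (cat.), CH2Cl2, 0 → 23 °C
Reagents that add atoms: acetic anhydride, CC(=O)OC(C)=O
Why: DMAP-catalysed acyl transfer to the only free hydroxyl; no stereocentre is touched.

Step 6
Reactants: 9 3β,4β-epoxy 5β-acetate
Product: 10 epoxy allyl chloride
Conditions: Ca(OCl)2, CO2 (solid), CH2Cl2–H2O, 0 °C
Reagents that add atoms: calcium hypochlorite, [Ca+2].[O-]Cl.[O-]Cl
Why: Ene-type allylic chlorination by hypochlorous acid (the carvone → 10-chlorocarvone reaction) at the only electron-rich alkene gives the 2-(chloromethyl)allyl group with no free hydroxyl present and no stereocentre touched.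

Step 7
Reactants: 10 epoxy allyl chloride
Product: 11 chlorohydrin allyl chloride
Conditions: LiCl, AcOH, THF, 40 °C
Reagents that add atoms: lithium chloride, [Li+].[Cl-]
Why: SN2 epoxide opening by chloride – Fürst–Plattner trans-diaxial attack from the α face at the less substituted C3, remote from the electron-withdrawing 5-OAc, gives 3α-Cl and 4β-OH.

Step 8
Reactants: 11 chlorohydrin allyl chloride
Product: 13 sulfinate-masked aldehyde, via enal 12 (not isolated)
Conditions: N-methylmorpholine N-oxide, NaHCO3, KI (cat.), MeCN, 40 °C; then MeSO2Na, AcOH, EtOH–H2O, 23 °C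
Reagents that add atoms: N-methylmorpholine N-oxide, C[N+]1([O-])CCOCC1; sodium methanesulfinate, [Na+].[O-]S(C)=O
Why: N-oxide (Kornblum-type) oxidation of the allylic chloride gives the 2-substituted acrolein, and sulfa-Michael addition of methanesulfinic acid masks C7=C14 so that nothing in the next step is a radical acceptor; the new C7 centre is a mixture that is erased in step 10.

Step 9
Reactants: 14 methyl (R)-glycidate
Product: 15 (R)-2-(oxiran-2-yl)propan-2-ol
Conditions: MeMgBr (2.1 equiv), THF, −78 → −30 °C; then pH 7 buffer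
Reagents that add atoms: methylmagnesium bromide, C[Mg]Br
Why: Double Grignard addition to the ester outruns epoxide opening at low temperature, and the glycidate stereocentre (future C10) is not involved.

Step 10
Reactants: 13 sulfinate-masked aldehyde; 15 (R)-2-(oxiran-2-yl)propan-2-ol
Product: 18 β-hydroxy enone, via iodohydrin 16 (not isolated), via sulfonyl hydroxy ketone 17 (not isolated)
Conditions: (nBu4N)4[W10O32] (2 mol%), NiBr2(dme) (10 mol%), 4,4′-di-tert-butyl-2,2′-bipyridine (12 mol%), 2,4,6-collidine hydroiodide (20 mol%), MeCN–acetone, 390 nm LEDs, 20 °C; then Et3N, CH2Cl2, 0 → 23 °C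
Reagents that add atoms: none
Why: Proposed new method: a redox- and proton-neutral coupling of an aldehyde C–H bond with a terminal epoxide – photoexcited decatungstate abstracts the formyl hydrogen of 13 (polarity-matched hydrogen-atom transfer) to give an acyl radical that is trapped by zerovalent nickel, catalytic hydrogen iodide opens 15 at its CH2 terminus to iodohydrin 16, oxidative addition of the C–I bond and reductive elimination from trivalent nickel form the C8–C9 bond, and the reduced polyoxotungstate returns its electron to monovalent nickel and its proton to iodide, so no base or reductant is needed, the bought C10 centre is never touched, and with the enal masked neither 13 nor 17 can take up radicals in a Giese sense before Et3N expels methanesulfinate (E1cB) to restore C7=C14; the closest known reactions are decatungstate/nickel acyl C–H arylation and alkylation of aldehydes with organic halides and the iodide-co-catalysed nickel cross-electrophile opening of terminal epoxides.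

Step 11
Reactants: 18 β-hydroxy enone
Product: 19 8,10-anti diol
Conditions: Me4NBH(OAc)3, MeCN–AcOH (1:1), −30 °C
Reagents that add atoms: none
Why: Evans–Saksena reduction – the C10 hydroxyl binds boron and delivers hydride intramolecularly through a chair transition state, giving the 1,3-anti (8R) alcohol under control of the bought C10 centre and leaving the esters and the conjugated alkene alone.

Step 12
Reactants: 19 8,10-anti diol; 5 angelic acid
Product: 20 target CNP0223769.1
Conditions: PPh3, DIAD, toluene, −20 → 0 °C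
Reagents that add atoms: none
Why: Mitsunobu esterification with inversion at the allylic C8 carbinol gives the (8S) angelate, while the neopentyl-type C10 hydroxyl and the two tertiary hydroxyls are too hindered for SN2 activation.

**Compound list**

1 | (S)-(+)-carvone, (5S)-2-methyl-5-(prop-1-en-2-yl)cyclohex-2-en-1-one | CC(=C)[C@H]1CC=C(C)C(=O)C1 | starting material
2 | trimethylsilyl dienol ether of 1 (C5–OSiMe3, double bonds C5=C6 and C3=C4) | CC(=C)[C@H]1CC=C(C)C(O[Si](C)(C)C)=C1 | intermediate
3 | 6α-(trimethylsilyloxy)carvone (silyloxy trans to isopropenyl) | CC(=C)[C@H]1CC=C(C)C(=O)[C@@H]1O[Si](C)(C)C | intermediate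
4 | 6α-hydroxycarvone, (5R,6R)-6-hydroxy-2-methyl-5-(prop-1-en-2-yl)cyclohex-2-en-1-one (OH trans to isopropenyl) | CC(=C)[C@H]1CC=C(C)C(=O)[C@@H]1O | intermediate
5 | angelic acid, (2Z)-2-methylbut-2-enoic acid | C/C=C(/C)C(=O)O | starting material
6 | 6β-angeloyloxycarvone, (1S,6R)-3-methyl-2-oxo-6-(prop-1-en-2-yl)cyclohex-3-en-1-yl (2Z)-2-methylbut-2-enoate (ester cis to isopropenyl) | CC(=C)[C@H]1CC=C(C)C(=O)[C@H]1OC(=O)/C(C)=C\C | intermediate
7 | allylic alcohol, (1S,2R,6R)-2-hydroxy-3-methyl-6-(prop-1-en-2-yl)cyclohex-3-en-1-yl (2Z)-2-methylbut-2-enoate (5β-OH, 6β-OAng, 3-ene) | CC(=C)[C@H]1CC=C(C)[C@@H](O)[C@H]1OC(=O)/C(C)=C\C | intermediate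
8 | epoxy alcohol: 3β,4β-epoxy, 4α-CH3, 5β-OH, 6β-OAng, C1 isopropenyl | CC(=C)[C@H]1C[C@H]2O[C@@]2(C)[C@@H](O)[C@H]1OC(=O)/C(C)=C\C | intermediate
9 | epoxy acetate: 3β,4β-epoxy, 5β-OAc, 6β-OAng, C1 isopropenyl | CC(=C)[C@H]1C[C@H]2O[C@@]2(C)[C@@H](OC(C)=O)[C@H]1OC(=O)/C(C)=C\C | intermediate
10 | epoxy allyl chloride: as 9, C1 substituent 3-chloroprop-1-en-2-yl (C7(=C14H2)–C8H2Cl) | C=C(CCl)[C@H]1C[C@H]2O[C@@]2(C)[C@@H](OC(C)=O)[C@H]1OC(=O)/C(C)=C\C | intermediate
11 | chlorohydrin allyl chloride: 3α-Cl, 4β-OH, 4α-CH3, 5β-OAc, 6β-OAng, C1 3-chloroprop-1-en-2-yl | C=C(CCl)[C@H]1C[C@H](Cl)[C@@](C)(O)[C@@H](OC(C)=O)[C@H]1OC(=O)/C(C)=C\C | intermediate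
12 | enal: ring as 11, C1 substituent 3-oxoprop-1-en-2-yl (C8 aldehyde) | C=C(C=O)[C@H]1C[C@H](Cl)[C@@](C)(O)[C@@H](OC(C)=O)[C@H]1OC(=O)/C(C)=C\C | intermediate
13 | sulfinate-masked aldehyde: ring as 11, C1 substituent 1-(methylsulfonyl)-3-oxopropan-2-yl (C7 epimers) | O=CC(CS(C)(=O)=O)[C@H]1C[C@H](Cl)[C@@](C)(O)[C@@H](OC(C)=O)[C@H]1OC(=O)/C(C)=C\C | intermediate
14 | methyl (R)-glycidate, methyl (2R)-oxirane-2-carboxylate | COC(=O)[C@H]1CO1 | starting material
15 | (R)-2-(oxiran-2-yl)propan-2-ol | CC(C)(O)[C@H]1CO1 | intermediate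
16 | (S)-1-iodo-3-methylbutane-2,3-diol | CC(C)(O)[C@H](O)CI | intermediate
17 | sulfonyl hydroxy ketone: ring as 11, side chain C7H(CH2SO2CH3)–C8(=O)–C9H2–(10R)-CH(OH)–C(CH3)2OH (C7 epimers) | CS(=O)(=O)CC(C(=O)C[C@@H](O)C(C)(C)O)[C@H]1C[C@H](Cl)[C@@](C)(O)[C@@H](OC(C)=O)[C@H]1OC(=O)/C(C)=C\C | intermediate
18 | β-hydroxy enone: ring as 11, side chain C7(=C14H2)–C8(=O)–C9H2–(10R)-CH(OH)–C(CH3)2OH | C=C(C(=O)C[C@@H](O)C(C)(C)O)[C@H]1C[C@H](Cl)[C@@](C)(O)[C@@H](OC(C)=O)[C@H]1OC(=O)/C(C)=C\C | intermediate
19 | 8,10-anti diol: as 18 with (8R)-CH(OH) | C=C([C@@H](C[C@@H](O)C(C)(C)O)O)[C@H]1C[C@H](Cl)[C@@](C)(O)[C@@H](OC(C)=O)[C@H]1OC(=O)/C(C)=C\C | intermediate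
20 | CNP0223769.1: 3α-Cl, 4β-OH, 5β-OAc, 6β-OAng, (8S)-OAng, (10R)-OH, 11-OH, 7(14)-ene | C=C([C@H](C[C@@H](O)C(C)(C)O)OC(=O)/C(C)=C\C)[C@H]1C[C@H](Cl)[C@@](C)(O)[C@@H](OC(C)=O)[C@H]1OC(=O)/C(C)=C\C | target

**Step count and risks**

Total: 12 steps. Longest linear sequence: 11 steps (1–8, then 10–12, from (S)-carvone); step 9 makes the epoxide partner.

Step 10 (the new reaction) is the most likely to fail. The α-branched acyl radical may lose CO, decatungstate may also abstract the carbinol C–H at C10 of the product, and reduction of nickel by the reduced polyoxotungstate may be slow. The fallback is polar and known, sets out from 11 and 15, and returns at 18. Chloride 11 is oxidised as in the first half of step 8 (N-methylmorpholine N-oxide, NaHCO3, KI cat., MeCN) and enal 12 is isolated. Epoxy alcohol 15 is deprotonated with n-BuLi and reductively lithiated with lithium 4,4′-di-tert-butylbiphenylide (THF, −78 °C) to the β-oxido alkyllithium F1. This is transmetalated with anhydrous CeCl3 to the organocerium reagent F2 and added to 12 at −78 °C (2.5 equiv, one being used up by the C4 hydroxyl), giving the C8-epimeric allylic alcohols F3. MnO2 in CH2Cl2 then oxidises only the allylic C8 carbinol to give 18.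

Step 12 (Mitsunobu at C8) may give SN2′ attack at C14 or cyclisation of the C11 hydroxyl onto the activated C8. The fallback uses retention instead of inversion, sets out from 18, and returns at 20. Enone 18 is reduced with Et2BOMe and NaBH4 (THF–MeOH, −78 °C, Narasaka–Prasad) to the 8,10-syn diol F4. Its allylic C8 hydroxyl is then acylated by the mixed anhydride F5, made from angelic acid 5 and 2,4,6-trichlorobenzoyl chloride with Et3N, in toluene at 80 °C without DMAP.

Step 2 (Mitsunobu at C6) works on a hindered α-hydroxy enone that may eliminate and aromatise to a carvacrol-type phenol. The fallback sets out from 1 and returns at 6. Silyl dienol ether 2, made as in the first operation of step 1, is brominated with NBS (THF, −78 °C) anti to the isopropenyl group to give 6α-bromocarvone F6. Cesium angelate F7 (from 5 and Cs2CO3) displaces the bromide in DMF at 0 °C with inversion.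

**Further compounds**

F1 | step 10 | trilithium species LiCH2–(R)-CH(OLi)–C(CH3)2OLi from 15 | [Li]C[C@@H](O[Li])C(C)(C)O[Li]
F2 | step 10 | organocerium reagent Cl2Ce–CH2–(S)-CH(OLi)–C(CH3)2OLi | Cl[Ce](Cl)C[C@@H](O[Li])C(C)(C)O[Li]
F3 | step 10 | allylic alcohols: as 19, both C8 epimers | C=C(C(O)C[C@@H](O)C(C)(C)O)[C@H]1C[C@H](Cl)[C@@](C)(O)[C@@H](OC(C)=O)[C@H]1OC(=O)/C(C)=C\C
F4 | step 12 | 8,10-syn diol: as 19 with (8S)-CH(OH) | C=C([C@H](C[C@@H](O)C(C)(C)O)O)[C@H]1C[C@H](Cl)[C@@](C)(O)[C@@H](OC(C)=O)[C@H]1OC(=O)/C(C)=C\C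
F5 | step 12 | angelic 2,4,6-trichlorobenzoic anhydride | C/C=C(/C)C(=O)OC(=O)c1c(Cl)cc(Cl)cc1Cl
F6 | step 2 | 6α-bromocarvone, (5R,6R)-6-bromo-2-methyl-5-(prop-1-en-2-yl)cyclohex-2-en-1-one (Br trans to isopropenyl) | CC(=C)[C@H]1CC=C(C)C(=O)[C@@H]1Br
F7 | step 2 | cesium angelate | [Cs+].C/C=C(/C)C([O-])=O
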